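**Assumption:** the target has no stereocentres, so "single enantiomer" is read as the single geometric isomer with all five stereogenic C=C bonds E (2′E,6′E,10′E,14′E,18′E). (E)-Piperylene, geranyl bromide, (2E,6E)-farnesyl chloride and 1-(trimethylsilyl)propyne are bought as such.

## Retrosynthetic overview (written in the order the bonds are made)

1. The quinone ring is the ring of o-cresol 1: dibromination (2), then oxidative dearomatisation gives bromoquinone 3, whose Br is a traceless regiodirector.
2. The benzo ring is formed second, de novo: 3 + (E)-piperylene 4, Diels–Alder/–HBr/aromatisation, gives naphthoquinone 5; its only quinonoid C–H is chloromethylated (6).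
3. Side chain (C3 + C10 + C15): TMS-propyne 7 + geranyl bromide 8 → enyne 9 → ω-alcohol 10 → bromide 11; head-to-tail allylbarium coupling with farnesyl chloride 12 gives C28 alkyne 13.
4. The last disconnection is C1′–C2′, not the usual ring–C1′ bond: syn-carboalumination of 13 sets the 2′E olefin and Ni(0) joins the alkenylalane to 6, giving target 14.

## Route

**Step 1**
Reactants: 1, o-cresol (2-methylphenol)
Product: 2, 2,4-dibromo-6-methylphenol
Conditions: Br2 (2.05 equiv), AcOH, 15 °C → rt
Reagents that add atoms: bromine, BrBr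
Why: Electrophilic aromatic bromination at the free ortho and para positions of the phenol.

**Step 2 (key step)**
Reactants: 2, 2,4-dibromo-6-methylphenol
Product: 3, 2-bromo-6-methyl-1,4-benzoquinone
Conditions: CrO3 (2.5 equiv), AcOH/H2O 1:1, 60–65 °C
Reagents that add atoms: chromium trioxide, O=[Cr](=O)=O (with water, O, as the source of the new C-4 oxygen)
Why: Oxidative dearomatisation of a p-bromophenol to the p-quinone with ipso loss of the para bromide (chromic acid oxidation); the cresol ring becomes the quinone ring and the surviving Br sits next to the carbonyl flanked by the methyl carbon, which programmes Step 3.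

**Step 3**
Reactants: 3, 2-bromo-6-methyl-1,4-benzoquinone; 4, (E)-penta-1,3-diene
Product: 5, 2,8-dimethylnaphthalene-1,4-dione
Conditions: 4 (3 equiv), PhMe, 40 °C, dark; then Et3N (1.5 equiv), rt; then MnO2 (or air), rt
Reagents that add atoms: none
Why: Halogen-directed Diels–Alder at the brominated C=C (the diene's CH2 terminus bonds to the unhalogenated C-3, so CH(CH3) bonds to C–Br), then E1cB loss of HBr and tautomerisation/oxidation to the aromatic ring; this places the new aryl methyl peri to the carbonyl that adjoins the quinone methyl.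

**Step 4**
Reactants: 5, 2,8-dimethylnaphthalene-1,4-dione
Product: 6, 2-(chloromethyl)-3,5-dimethylnaphthalene-1,4-dione
Conditions: 37% aq. CH2O, HCl (g), AcOH, rt, dark
Reagents that add atoms: formaldehyde, C=O; hydrogen chloride, Cl
Why: Acid-mediated chloromethylation (Blanc/Prins-type hydroxymethylation then chloride substitution), the known conversion of menadione to its chloromethyl derivative; 5 has a single quinonoid C–H, so the reaction is regiospecific.

**Step 5**
Reactants: 7, 1-(trimethylsilyl)propyne; 8, geranyl bromide ((2E)-1-bromo-3,7-dimethylocta-2,6-diene)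
Product: 9, [(5E)-6,10-dimethylundeca-5,9-dien-1-yn-1-yl]trimethylsilane
Conditions: 7, n-BuLi, THF, −78 → −20 °C; then 8, −78 → 0 °C
Reagents that add atoms: none
Why: SN2 alkylation of the propargylic anion of TMS-propyne at the primary allylic bromide; the 5E olefin (future 6′E) is carried in from geranyl bromide.

**Step 6**
Reactants: 9
Product: 10, (2E,6E)-2,6-dimethyl-11-(trimethylsilyl)undeca-2,6-dien-10-yn-1-ol
Conditions: SeO2 (0.3 equiv), t-BuOOH (3 equiv), salicylic acid (0.1 equiv), CH2Cl2, 0 °C → rt; then NaBH4, MeOH, 0 °C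
Reagents that add atoms: tert-butyl hydroperoxide, CC(C)(C)OO (oxygen delivered via selenium dioxide, O=[Se]=O)
Why: Sharpless SeO2/TBHP allylic oxidation (ene reaction then [2,3]-shift) oxidises the E-methyl of the terminal isopropylidene, which fixes the future 10′E geometry; NaBH4 returns any over-oxidised enal.

**Step 7**
Reactants: 10
Product: 11, [(5E,9E)-11-bromo-6,10-dimethylundeca-5,9-dien-1-yn-1-yl]trimethylsilane
Conditions: CBr4, PPh3, CH2Cl2, −20 → 0 °C; used at once
Reagents that add atoms: carbon tetrabromide, BrC(Br)(Br)Br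
Why: Appel bromination of the primary allylic alcohol, cold, without allylic transposition or E/Z erosion.

**Step 8**
Reactants: 11; 12, (2E,6E)-farnesyl chloride
Product: 13, (5E,9E,13E,17E)-6,10,14,18,22-pentamethyltricosa-5,9,13,17,21-pentaen-1-yne
Conditions: 12, Rieke Ba (BaI2, 2 Li biphenylide), THF, −78 °C; then 11, −78 °C; then MeOH, K2CO3, rt
Reagents that add atoms: none
Why: Yamamoto allylbarium cross-coupling is α,α′-selective (SN2, head-to-tail) and keeps all E olefins at −78 °C; the methanolic K2CO3 quench removes the alkynyl TMS group.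

**Step 9**
Reactants: 13; 6
Product: 14, 2-[(2E,6E,10E,14E,18E)-3,7,11,15,19,23-hexamethyltetracosa-2,6,10,14,18,22-hexaen-1-yl]-3,5-dimethylnaphthalene-1,4-dione (target)
Conditions: 13 (1.2 equiv), Me3Al (2 equiv), Cp2ZrCl2 (0.25 equiv), ClCH2CH2Cl, 0 °C → rt; evaporate, THF; then 6, NiCl2(PPh3)2/2 n-BuLi (5 mol % Ni(0)), 0 °C → rt
Reagents that add atoms: trimethylaluminium, C[Al](C)C (delivers the C-3′ methyl)
Why: Negishi Zr-catalysed carboalumination adds Me–Al syn across the terminal alkyne to give the (E)-alkenylalane, and Ni(0)-catalysed sp2–sp3 coupling with the chloromethylquinone (Lipshutz-type) forms C1′–C2′ with retention, setting 2′E directly.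

## Compound list

1 | o-cresol (2-methylphenol) | Cc1ccccc1O | starting material
2 | 2,4-dibromo-6-methylphenol | Cc1cc(Br)cc(Br)c1O | intermediate
3 | 2-bromo-6-methyl-1,4-benzoquinone | CC1=CC(=O)C=C(Br)C1=O | intermediate
4 | (E)-penta-1,3-diene (piperylene) | C/C=C/C=C | starting material
5 | 2,8-dimethylnaphthalene-1,4-dione | CC1=CC(=O)c2cccc(C)c2C1=O | intermediate
6 | 2-(chloromethyl)-3,5-dimethylnaphthalene-1,4-dione | CC1=C(CCl)C(=O)c2cccc(C)c2C1=O | intermediate
7 | 1-(trimethylsilyl)propyne | CC#C[Si](C)(C)C | starting material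
8 | geranyl bromide | CC(C)=CCC/C(C)=C/CBr | starting material
9 | [(5E)-6,10-dimethylundeca-5,9-dien-1-yn-1-yl]trimethylsilane | CC(C)=CCC/C(C)=C/CCC#C[Si](C)(C)C | intermediate
10 | (2E,6E)-2,6-dimethyl-11-(trimethylsilyl)undeca-2,6-dien-10-yn-1-ol | OC/C(C)=C/CC/C(C)=C/CCC#C[Si](C)(C)C | intermediate
11 | [(5E,9E)-11-bromo-6,10-dimethylundeca-5,9-dien-1-yn-1-yl]trimethylsilane | BrC/C(C)=C/CC/C(C)=C/CCC#C[Si](C)(C)C | intermediate
12 | (2E,6E)-farnesyl chloride | CC(C)=CCC/C(C)=C/CC/C(C)=C/CCl | starting material
13 | (5E,9E,13E,17E)-6,10,14,18,22-pentamethyltricosa-5,9,13,17,21-pentaen-1-yne | CC(C)=CCC/C(C)=C/CC/C(C)=C/CC/C(C)=C/CC/C(C)=C/CCC#C | intermediate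
14 | 2-[(2E,6E,10E,14E,18E)-3,7,11,15,19,23-hexamethyltetracosa-2,6,10,14,18,22-hexaen-1-yl]-3,5-dimethylnaphthalene-1,4-dione | CC(C)=CCC/C(C)=C/CC/C(C)=C/CC/C(C)=C/CC/C(C)=C/CC/C(C)=C/CC1=C(C)C(=O)c2c(C)cccc2C1=O | target

## Summary

Total steps: 9. Compound 2 is itself an inexpensive catalogue chemical; buying it gives 8.
Longest linear sequence: 5 steps (1 → 2 → 3 → 5 → 6 → 14, or 7/8 → 9 → 10 → 11 → 13 → 14).

Steps most likely to fail, with a fallback that changes the approach:

- **Step 6 (SeO2 ω-oxidation).** The internal trisubstituted olefin can compete with the terminal one, and over-oxidation lowers the yield. Fallback: van Tamelen terminal functionalisation instead of C–H oxidation: NBS/aq. THF bromohydrin on the terminal olefin, epoxide, HIO4 cleavage to the aldehyde, E-selective Wittig with Ph3P=C(CH3)CO2Et, then DIBAL-H to give 10.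
- **Step 8 (allylbarium coupling).** Rieke barium is demanding to prepare, and Wurtz homocoupling or γ-attack are possible. Fallback: Biellmann sulfone coupling: lithiated (2E,6E)-farnesyl p-tolyl sulfone alkylated with 11, then Pd(dppp)Cl2/LiBHEt3 reductive desulfonylation and K2CO3/MeOH desilylation.
- **Step 3 (Diels–Alder regiocontrol and one-pot aromatisation).** Piperylene is only weakly polarised, so some 2,5-dimethyl isomer may form. Fallback: change the control element to a single carbonyl: 4,4-dimethoxy-2-methylcyclohexa-2,5-dienone (PhI(OAc)2/MeOH on 4-methoxy-2-methylphenol) as dienophile, where the "ortho" rule places CH(CH3) α to the lone C=O, then ketal hydrolysis and DDQ aromatisation to 5.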